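## The problem

Compound 17 is an open-chain 8,8'-lignan: a four-carbon chain C7–C8–C8'–C7' between a guaiacyl ring (on C7) and a syringyl ring (on C7'), with methyl C9 on C8 and acetoxymethyl C9' on C8'. No ring has to be closed. The two aryl ends differ only by one methoxy group, so they must enter as separate, differentiated pieces. The two adjacent stereocentres, C8 (S) and C8' (R), lie in a flexible chain, and C8 has no polar neighbour of its own, so it is best set under control of C8' or of a temporary third centre. C9 and C9' stand at different oxidation levels, so any plan that makes them alike pays for it later in redox corrections. Sensitive groups are the two free phenols and electron-rich arenes (oxidants, ozone, strong acid) and the primary acetate (bases, nucleophiles). Any intermediate oxygenated at C7 also carries a para-alkoxybenzylic, allylic C–O bond that ionises readily in acid. The enabling feature is that C9' is the only oxygenated sp3 carbon and sits on C8', which is 1,3 to benzylic C7 across C8. An oxygen on C7 can therefore hand a CH2O unit to C8' through a five-membered [2,3] transition state. The C7=C8 styrene left behind has the new CH2OH homoallylic to it, placed to steer the reduction that creates C8.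

## Retrosynthesis

**17 to 16 to 15.** The two phenolic O–benzyl bonds and the acetyl C–O bond are cut. Free phenols and an acetate would not survive the organometallic steps, so the phenols are carried as benzyl ethers and the acetate is put on last but one. Benzyl is preferred to silyl or acetal groups because it tolerates alkyllithium and hydride bases and leaves by neutral hydrogenolysis, which touches neither the acetate nor the stereocentres of the saturated chain. The forward steps are an acylation of primary alcohol 15 to 16 and a double debenzylation, with no selectivity question.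

**15 to 14.** The C7–H and C8–H bonds are cut, which leads back to Z-styrene 14. Compared with creating C8 by enolate methylation, this keeps C9 an untouched methyl group and removes one stereocentre. The forward hydrogenation must add to one face of C7=C8. In 14 the aryl group is cis to C8', so allylic 1,3-strain fixes the conformation about C8–C8', and the homoallylic hydroxyl can direct a cationic iridium catalyst to a single face.

**14 to 12 (through 13).** The C9'–C8' bond is cut. The neighbouring cuts at C8' (benzylation at C7', or the C8–C8' bond) need an auxiliary or build both centres with C9 and C9' at the wrong oxidation level. This cut trades a carbon stereocentre for a carbinol centre at C7, which is far easier to make enantioselectively, and removes C9' as a one-carbon tin reagent. Precursor 12 has one stereocentre and an E-alkene. The forward step must be a [2,3] and not a [1,2] shift, must transfer chirality fully, and must give the Z-styrene.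

**12 to 10 and 11.** The O–CH2 bond is cut. The stannylmethyl ether comes from allylic alcohol 10 and commercial iodomethylstannane 11 by alkylation. The forward step must stay basic, because 10 ionises in acid.

**10 to 4 and 6 (through 7, 8 and 9).** The aryl–C7 bond is cut. The neighbouring option, asymmetric reduction of the corresponding aryl alkenyl ketone, asks a catalyst to tell an electron-rich aryl group from an α-methylalkenyl group of similar size, and neither the sense nor the level of induction can be predicted. An aldehyde offers hydrogen against carbon, which a chiral amino-alkoxide zinc catalyst distinguishes by an established model. The cut is also convergent: the complete carbon skeleton apart from C9' arises in the step that sets C7. The forward reaction must be a clean 1,2-addition of the mixed arylzinc 9 to enal 4, with high enantioselectivity and no deprotonation at the benzylic γ-position.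

**4 to 2 and 3.** The C8=C8' double bond is cut by cross-metathesis between allylarene 2 and commercial methacrolein 3. The alternative, cleaving 2 to an arylacetaldehyde and olefinating it, costs a step and passes through a labile aldehyde. The forward reaction must give the E-enal and must not move the allyl double bond into conjugation with the ring.

**2 to 1, and 6 to 5.** The benzyl ethers are cut, leading to commercial phenols 1 and 5.

## Roads not taken

**Alternative 1: trans-methylation of a lactone.** Here the C8–C9 bond is cut. Lactone A1, whose carbonyl carbon is C7 and whose ring oxygen sits on C9', carries the syringylmethyl group at C8'. Its lithium enolate is methylated anti to that group to give A2. Aryllithium 7 then opens the lactone at C7, and the benzylic carbonyl oxygen is removed at the end.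
- Merits: every step is textbook chemistry. The trans selectivity of alkylating β-substituted butyrolactone enolates is dependable, and the final hydrogenolysis can remove the benzylic oxygen and both benzyl groups together.
- Weak points: A1 needs a stoichiometric auxiliary or a separate asymmetric hydrogenation. After ring opening, C8 sits α to an aryl ketone and can epimerise. The γ-hydroxy ketone can close to a tetrahydrofuran under the acidic deoxygenation unless it is acetylated first. The route is about eleven steps.
- Comparison: in predictability this road is better than the chosen one, and it is kept as the fallback for the key step. The chosen plan sets against it nine steps, a convergent union of the two aryl halves, chirality from a catalyst, and no carbonyl-flanked stereocentre.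

**Alternative 2: redox-relay Heck arylation.** Here the syringyl–C7' bond is cut. An arylpalladium species, made from the syringyl boronic acid under a divalent palladium catalyst with a chiral pyridine–oxazoline ligand and dioxygen, adds to a 2-methylene alcohol that already holds C8. The aryl group goes to C7' and palladium to C8', and palladium then walks to C9' to release aldehyde A3.
- Merits: it would be the shortest road on paper and is catalytic. C9' arrives at the aldehyde level in the step that attaches the second ring.
- Weak points: the new centre C8' is not the arylated carbon. It is formed at the palladium-bearing carbon and fixed only if the palladium hydride re-adds without leaving the enol, so any enol dissociation erases it. A3 is an α-branched aldehyde that epimerises easily. The electron-rich boronic acid is exposed to copper and oxygen. The alkenol still needs its own asymmetric synthesis of C8, with catalyst and substrate control to be matched.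
- Comparison: it is better in step economy, but stereocontrol of this kind has no close precedent. The chosen plan sets against it known reaction types throughout and a clear model for each new centre.

**Alternative 3: Ireland–Claisen union of two phenylpropanoid halves.** Here the C8–C8' bond is cut. The kinetic silyl ketene acetal of an ester, made from a 3-(guaiacyl)propanoic acid and an enantiopure secondary E-allylic alcohol bearing the syringylmethyl group, rearranges through a chair to acid A4.
- Merits: the central bond and both stereocentres form in one well-understood step from two halves of similar size. In bond-forming efficiency this is the best of the four.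
- Weak points: in A4, C9 is a carboxylic acid that must be taken down to methyl (reduction, activation, hydride displacement). C9' is hidden in a propenyl group that must be cleaved oxidatively in the presence of two electron-rich arenes. About six steps follow the rearrangement, and enolate geometry decides the diastereomer ratio.
- Comparison: the chosen plan forms only one skeletal bond in its key step. It sets against that a C9 that is methyl from the start and a C9' that arrives as CH2OH, so only three steps follow the rearrangement.

Key step: step 6

Assumption: amino-alkoxide zinc catalysts of the isoborneol family are taken to send the transferred group to the Si face of an aldehyde with the (2S) ligand, as in their alkyl transfers, so the (2R) ligand is specified in step 4; if the sense proves opposite for enal 4, the other ligand enantiomer is used with no other change.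

## Route

Step 1
Reactants: 1 4-allyl-2,6-dimethoxyphenol
Product: 2 5-allyl-2-(benzyloxy)-1,3-dimethoxybenzene
Conditions: BnBr, K2CO3, DMF, rt
Reagents that add atoms: benzyl bromide, BrCc1ccccc1
Why: Williamson etherification of an acidic phenol; the benzyl ether withstands metathesis, organolithium and hydride conditions and is removed by hydrogenolysis in the last step.

Step 2
Reactants: 2 5-allyl-2-(benzyloxy)-1,3-dimethoxybenzene; 3 methacrolein
Product: 4 (E)-4-[4-(benzyloxy)-3,5-dimethoxyphenyl]-2-methylbut-2-enal
Conditions: 3 (5 equiv), second-generation Grubbs catalyst RuCl2(=CHPh)(PCy3)(H2IMes) (5 mol %), 1,4-benzoquinone (10 mol %), CH2Cl2, 40 °C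
Reagents that add atoms: none
Why: Olefin cross-metathesis of a terminal allylarene with excess methacrolein, which does not homodimerise; trisubstituted enals form under thermodynamic control as the E isomer (formyl trans to the arylmethyl chain), and benzoquinone suppresses ruthenium hydride-induced double-bond migration.

Step 3
Reactants: 5 4-bromo-2-methoxyphenol
Product: 6 1-(benzyloxy)-4-bromo-2-methoxybenzene
Conditions: BnBr, K2CO3, DMF, rt
Reagents that add atoms: benzyl bromide, BrCc1ccccc1
Why: Williamson etherification; the aryl bromide is untouched and serves as the handle for metalation.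

Step 4
Reactants: 6 1-(benzyloxy)-4-bromo-2-methoxybenzene; 4 (E)-4-[4-(benzyloxy)-3,5-dimethoxyphenyl]-2-methylbut-2-enal
Product: 10 (S,E)-1-[4-(benzyloxy)-3-methoxyphenyl]-4-[4-(benzyloxy)-3,5-dimethoxyphenyl]-2-methylbut-2-en-1-ol, via aryllithium 7 (not isolated), via arylzinc chloride 8 (not isolated), via aryl(butyl)zinc 9 (not isolated)
Conditions: 6 (2 equiv), n-BuLi, t-BuOMe, −78 °C; ZnCl2, 0 °C; n-BuLi; TEEDA (N,N,N',N'-tetraethylethylenediamine); (2R)-(+)-3-exo-morpholinoisoborneol (5 mol %), toluene; then 4, 0 °C; aq NH4Cl
Reagents that add atoms: none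
Why: Catalytic enantioselective aryl transfer from a mixed aryl(alkyl)zinc to an aldehyde under a β-amino alcohol ligand, a reaction type established for α-branched enals; the aryl group of 9 is transferred in preference to butyl, TEEDA binds LiCl so that the uncatalysed racemic addition is suppressed, and the (2R) ligand directs the aryl group to the Re face of the C=O group, which makes C7 S.

Step 5
Reactants: 10 (S,E)-1-[4-(benzyloxy)-3-methoxyphenyl]-4-[4-(benzyloxy)-3,5-dimethoxyphenyl]-2-methylbut-2-en-1-ol; 11 tributyl(iodomethyl)stannane
Product: 12 tributyl({[(S,E)-1-[4-(benzyloxy)-3-methoxyphenyl]-4-[4-(benzyloxy)-3,5-dimethoxyphenyl]-2-methylbut-2-en-1-yl]oxy}methyl)stannane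
Conditions: KH, THF, 0 °C; then 11, 0 °C → rt
Reagents that add atoms: none
Why: Williamson etherification of the potassium alkoxide with the reactive iodomethylstannane, the standard way to Wittig–Still substrates; no bond at C7 is broken, so its configuration is kept, and the basic medium avoids ionisation of the acid-labile benzylic allylic alcohol.

Step 6
Reactants: 12 tributyl({[(S,E)-1-[4-(benzyloxy)-3-methoxyphenyl]-4-[4-(benzyloxy)-3,5-dimethoxyphenyl]-2-methylbut-2-en-1-yl]oxy}methyl)stannane
Product: 14 (R,Z)-2-[4-(benzyloxy)-3,5-dimethoxybenzyl]-4-[4-(benzyloxy)-3-methoxyphenyl]-3-methylbut-3-en-1-ol, via α-alkoxymethyllithium 13 (not isolated)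
Conditions: n-BuLi (1.5 equiv), THF, −78 °C; then aq NH4Cl
Reagents that add atoms: none
Why: Tin–lithium exchange at −78 °C is faster than any deprotonation and gives the unstabilised α-alkoxymethyllithium 13, which undergoes the concerted, suprafacial [2,3]-sigmatropic (Wittig–Still) shift: the carbanion carbon C9' bonds to C8' while the C7–O bond breaks and the double bond moves to C7=C8. The closest known reaction type is the Wittig–Still rearrangement of stannylmethyl ethers of secondary 2-methylallylic alcohols, which gives Z-trisubstituted homoallylic alcohols with 1,3-chirality transfer; no ring is closed. In the early five-membered envelope transition state the C7 aryl group takes the pseudo-axial position, because the pseudo-equatorial one eclipses the C8 methyl group whereas the pseudo-axial one meets only the C8' hydrogen of the E-alkene; this fixes the Z geometry of the new styrene. With the aryl group so placed, the oxygen of (S)-12 lies over one face of the allyl unit only, and C9' is delivered to that face of C8', which makes C8' R. The step needs [2,3] to beat [1,2] migration, one envelope to dominate and 12 to be geometrically pure; the low temperature, the 2-methyl substituent and the E-selective origin of the alkene in step 2 are relied on for this. The aryl benzyl ethers and benzylic CH2 groups are not metalated by n-BuLi at −78 °C on the time scale of the exchange.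

Step 7
Reactants: 14 (R,Z)-2-[4-(benzyloxy)-3,5-dimethoxybenzyl]-4-[4-(benzyloxy)-3-methoxyphenyl]-3-methylbut-3-en-1-ol
Product: 15 (2R,3S)-2-[4-(benzyloxy)-3,5-dimethoxybenzyl]-4-[4-(benzyloxy)-3-methoxyphenyl]-3-methylbutan-1-ol
Conditions: H2 (1 atm), [Ir(cod)(PCy3)(py)]PF6 (5 mol %), CH2Cl2, 0 °C → rt
Reagents that add atoms: none
Why: Hydroxyl-directed homogeneous hydrogenation of a homoallylic alcohol on a cationic monovalent iridium catalyst; allylic 1,3-strain between the C7 aryl group and the substituents on C8' holds the C8'–H bond in the alkene plane, the CH2OH group then lies over one face, and the iridium bound to it delivers both hydrogens to that face, which makes C8 S. Benzyl ethers are not cleaved by this catalyst.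

Step 8
Reactants: 15 (2R,3S)-2-[4-(benzyloxy)-3,5-dimethoxybenzyl]-4-[4-(benzyloxy)-3-methoxyphenyl]-3-methylbutan-1-ol
Product: 16 (2R,3S)-2-[4-(benzyloxy)-3,5-dimethoxybenzyl]-4-[4-(benzyloxy)-3-methoxyphenyl]-3-methylbutyl acetate
Conditions: Ac2O, pyridine, DMAP (cat.), CH2Cl2, 0 °C → rt
Reagents that add atoms: acetic anhydride, CC(=O)OC(C)=O
Why: Nucleophile-catalysed acylation of the only free hydroxyl group; both phenols are still benzylated, so no regiochemical question arises.

Step 9
Reactants: 16 (2R,3S)-2-[4-(benzyloxy)-3,5-dimethoxybenzyl]-4-[4-(benzyloxy)-3-methoxyphenyl]-3-methylbutyl acetate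
Product: 17 (2R,3S)-2-(4-hydroxy-3,5-dimethoxybenzyl)-4-(4-hydroxy-3-methoxyphenyl)-3-methylbutyl acetate
Conditions: H2 (1 atm), 10% Pd/C, EtOAc, rt
Reagents that add atoms: none
Why: Hydrogenolysis of aryl benzyl ethers under neutral conditions; the primary acetate, the benzylic CH2 groups and both stereocentres are inert.

## Compound list

1 | 4-allyl-2,6-dimethoxyphenol | C=CCc1cc(OC)c(O)c(OC)c1 | starting material
2 | 5-allyl-2-(benzyloxy)-1,3-dimethoxybenzene | C=CCc1cc(OC)c(OCc2ccccc2)c(OC)c1 | intermediate
3 | methacrolein (2-methylprop-2-enal) | CC(=C)C=O | starting material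
4 | (E)-4-[4-(benzyloxy)-3,5-dimethoxyphenyl]-2-methylbut-2-enal | O=C/C(C)=C/Cc1cc(OC)c(OCc2ccccc2)c(OC)c1 | intermediate
5 | 4-bromo-2-methoxyphenol | COc1cc(Br)ccc1O | starting material
6 | 1-(benzyloxy)-4-bromo-2-methoxybenzene | COc1cc(Br)ccc1OCc1ccccc1 | intermediate
7 | [4-(benzyloxy)-3-methoxyphenyl]lithium | COc1cc([Li])ccc1OCc1ccccc1 | intermediate (not isolated)
8 | [4-(benzyloxy)-3-methoxyphenyl]zinc chloride | COc1cc([Zn]Cl)ccc1OCc1ccccc1 | intermediate (not isolated)
9 | butyl[4-(benzyloxy)-3-methoxyphenyl]zinc | CCCC[Zn]c1ccc(OCc2ccccc2)c(OC)c1 | intermediate (not isolated)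
10 | (S,E)-1-[4-(benzyloxy)-3-methoxyphenyl]-4-[4-(benzyloxy)-3,5-dimethoxyphenyl]-2-methylbut-2-en-1-ol | COc1cc([C@@H](O)/C(C)=C/Cc2cc(OC)c(OCc3ccccc3)c(OC)c2)ccc1OCc1ccccc1 | intermediate
11 | tributyl(iodomethyl)stannane | CCCC[Sn](CCCC)(CCCC)CI | starting material
12 | tributyl({[(S,E)-1-[4-(benzyloxy)-3-methoxyphenyl]-4-[4-(benzyloxy)-3,5-dimethoxyphenyl]-2-methylbut-2-en-1-yl]oxy}methyl)stannane | COc1cc([C@@H](OC[Sn](CCCC)(CCCC)CCCC)/C(C)=C/Cc2cc(OC)c(OCc3ccccc3)c(OC)c2)ccc1OCc1ccccc1 | intermediate
13 | ({[(S,E)-1-[4-(benzyloxy)-3-methoxyphenyl]-4-[4-(benzyloxy)-3,5-dimethoxyphenyl]-2-methylbut-2-en-1-yl]oxy}methyl)lithium | COc1cc([C@@H](OC[Li])/C(C)=C/Cc2cc(OC)c(OCc3ccccc3)c(OC)c2)ccc1OCc1ccccc1 | intermediate (not isolated)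
14 | (R,Z)-2-[4-(benzyloxy)-3,5-dimethoxybenzyl]-4-[4-(benzyloxy)-3-methoxyphenyl]-3-methylbut-3-en-1-ol | COc1cc(/C=C(C)\[C@H](CO)Cc2cc(OC)c(OCc3ccccc3)c(OC)c2)ccc1OCc1ccccc1 | intermediate
15 | (2R,3S)-2-[4-(benzyloxy)-3,5-dimethoxybenzyl]-4-[4-(benzyloxy)-3-methoxyphenyl]-3-methylbutan-1-ol | COc1cc(C[C@H](C)[C@H](CO)Cc2cc(OC)c(OCc3ccccc3)c(OC)c2)ccc1OCc1ccccc1 | intermediate
16 | (2R,3S)-2-[4-(benzyloxy)-3,5-dimethoxybenzyl]-4-[4-(benzyloxy)-3-methoxyphenyl]-3-methylbutyl acetate | COc1cc(C[C@H](C)[C@H](COC(C)=O)Cc2cc(OC)c(OCc3ccccc3)c(OC)c2)ccc1OCc1ccccc1 | intermediate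
17 | (2R,3S)-2-(4-hydroxy-3,5-dimethoxybenzyl)-4-(4-hydroxy-3-methoxyphenyl)-3-methylbutyl acetate | COc1cc(C[C@H](C)[C@H](COC(C)=O)Cc2cc(OC)c(O)c(OC)c2)ccc1O | target

## Step count and risks

Total step count: 9. Longest linear sequence: 8 steps (steps 1, 2, 4, 5, 6, 7, 8 and 9).

**Step 6 (key step).** The most likely failure is diversion of the α-alkoxymethyllithium into a [1,2] shift. The migrating carbon C7 is both benzylic and allylic, so a radical-pair pathway is unusually accessible. Less likely are proton abstraction at C7–H and partial loss of Z selectivity, which would also lower the chirality transfer. The fallback gives up the sigmatropic transfer and sets C8' by auxiliary-controlled alkylation and C8 by lactone methylation. It sets out from 2, uses aryllithium 7 made from 6, and comes back to the route at the target 17.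
- Hydroboration–oxidation of 2 (9-BBN, THF; NaOH, H2O2) should give 3-[4-(benzyloxy)-3,5-dimethoxyphenyl]propan-1-ol F1.
- Oxidation (TEMPO, PhI(OAc)2, MeCN/H2O) should give 3-[4-(benzyloxy)-3,5-dimethoxyphenyl]propanoic acid F2.
- Coupling through the pivaloyl mixed anhydride with lithiated (S)-4-benzyloxazolidin-2-one should give (S)-4-benzyl-3-{3-[4-(benzyloxy)-3,5-dimethoxyphenyl]propanoyl}oxazolidin-2-one F3.
- Alkylation of its sodium enolate (NaHMDS, THF, −78 °C; tert-butyl bromoacetate), anti to the auxiliary benzyl group, should give tert-butyl (R)-4-[(S)-4-benzyl-2-oxooxazolidin-3-yl]-3-[4-(benzyloxy)-3,5-dimethoxybenzyl]-4-oxobutanoate F4.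
- LiBH4 should remove the auxiliary reductively to tert-butyl (R)-4-[4-(benzyloxy)-3,5-dimethoxyphenyl]-3-(hydroxymethyl)butanoate F5.
- Acid (TsOH, toluene) should close this to (R)-4-[4-(benzyloxy)-3,5-dimethoxybenzyl]dihydrofuran-2(3H)-one F6, identical with A1.
- Enolate methylation (LDA, THF, −78 °C; MeI), trans to the ring substituent, should give (3R,4R)-4-[4-(benzyloxy)-3,5-dimethoxybenzyl]-3-methyldihydrofuran-2(3H)-one F7, identical with A2.
- Addition of 7 at −78 °C should open the lactone to (2R,3R)-1-[4-(benzyloxy)-3-methoxyphenyl]-3-[4-(benzyloxy)-3,5-dimethoxybenzyl]-4-hydroxy-2-methylbutan-1-one F8.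
- Acetylation (Ac2O, pyridine) should give (2R,3R)-2-[4-(benzyloxy)-3,5-dimethoxybenzyl]-4-[4-(benzyloxy)-3-methoxyphenyl]-3-methyl-4-oxobutyl acetate F9.
- Hydrogenolysis (H2, Pd/C, AcOH, cat. HClO4) should remove the benzylic carbonyl oxygen and both benzyl groups to give 17.

**Step 4.** The risks are insufficient facial discrimination on this γ-aryl enal, competing butyl transfer, and racemic background addition by organolithium not fully converted to zinc. The fallback separates bond formation from stereocontrol. It sets out from 4 and aryllithium 7 and comes back at 10.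
- Direct addition of 7 to 4 (THF, −78 °C) should give racemic (E)-1-[4-(benzyloxy)-3-methoxyphenyl]-4-[4-(benzyloxy)-3,5-dimethoxyphenyl]-2-methylbut-2-en-1-ol F10.
- MnO2 in CH2Cl2 should oxidise it to (E)-1-[4-(benzyloxy)-3-methoxyphenyl]-4-[4-(benzyloxy)-3,5-dimethoxyphenyl]-2-methylbut-2-en-1-one F11.
- Corey–Bakshi–Shibata reduction should then give 10. The reagents are 1-methyl-3,3-diphenyltetrahydro-1H,3H-pyrrolo[1,2-c][1,3,2]oxazaborole (single enantiomer giving the S alcohol) and catecholborane in toluene at −78 °C.
- Which enantiomer gives (S)-10 depends on whether the α-methylalkenyl flank acts as the larger group. This is not known in advance; the sense would be checked on the first run and the catalyst enantiomer chosen accordingly.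

**Step 7.** The risks are incomplete facial selectivity if hydroxyl binding does not outweigh undirected addition in this flexible chain, and double-bond migration or catalyst deactivation before the hindered styrene is consumed. The fallback replaces substrate direction by catalyst control. It sets out from 14 and comes back at 16.
- Acetylation (Ac2O, pyridine, DMAP) should give (R,Z)-2-[4-(benzyloxy)-3,5-dimethoxybenzyl]-4-[4-(benzyloxy)-3-methoxyphenyl]-3-methylbut-3-en-1-yl acetate F12.
- F12 would be hydrogenated with a chiral iridium phosphinooxazoline catalyst, [Ir(cod)(L)][B(C6H3-3,5-(CF3)2)4] with L = 4-tert-butyl-2-[2-(diphenylphosphanyl)phenyl]-4,5-dihydrooxazole, under H2 (50 bar) in CH2Cl2.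
- The ligand enantiomer that matches the existing C8' centre would be found by trying both.

**Step 2.** The risks are migration of the allyl double bond into conjugation with the arene before metathesis, which shortens the chain by one carbon, and slow turnover with the 1,1-disubstituted partner. The fallback builds the enal by carbonyl olefination. It sets out from 2 and comes back at 4.
- Lemieux–Johnson cleavage (OsO4 cat., NaIO4, 2,6-lutidine, dioxane/H2O) should give 2-[4-(benzyloxy)-3,5-dimethoxyphenyl]acetaldehyde F13.
- F13 would be used crude in a Wittig reaction with 2-(triphenylphosphoranylidene)propanal (toluene, 80 °C) to give E-enal 4.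

## Further compounds

F1 | step 6 | 3-[4-(benzyloxy)-3,5-dimethoxyphenyl]propan-1-ol | OCCCc1cc(OC)c(OCc2ccccc2)c(OC)c1
F2 | step 6 | 3-[4-(benzyloxy)-3,5-dimethoxyphenyl]propanoic acid | OC(=O)CCc1cc(OC)c(OCc2ccccc2)c(OC)c1
F3 | step 6 | (S)-4-benzyl-3-{3-[4-(benzyloxy)-3,5-dimethoxyphenyl]propanoyl}oxazolidin-2-one | O=C(CCc1cc(OC)c(OCc2ccccc2)c(OC)c1)N1[C@@H](Cc2ccccc2)COC1=O
F4 | step 6 | tert-butyl (R)-4-[(S)-4-benzyl-2-oxooxazolidin-3-yl]-3-[4-(benzyloxy)-3,5-dimethoxybenzyl]-4-oxobutanoate | CC(C)(C)OC(=O)C[C@@H](Cc1cc(OC)c(OCc2ccccc2)c(OC)c1)C(=O)N1[C@@H](Cc2ccccc2)COC1=O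
F5 | step 6 | tert-butyl (R)-4-[4-(benzyloxy)-3,5-dimethoxyphenyl]-3-(hydroxymethyl)butanoate | CC(C)(C)OC(=O)C[C@H](CO)Cc1cc(OC)c(OCc2ccccc2)c(OC)c1
F6 | step 6 | (R)-4-[4-(benzyloxy)-3,5-dimethoxybenzyl]dihydrofuran-2(3H)-one | O=C1C[C@H](CO1)Cc1cc(OC)c(OCc2ccccc2)c(OC)c1
F7 | step 6 | (3R,4R)-4-[4-(benzyloxy)-3,5-dimethoxybenzyl]-3-methyldihydrofuran-2(3H)-one | O=C1[C@H](C)[C@H](CO1)Cc1cc(OC)c(OCc2ccccc2)c(OC)c1
F8 | step 6 | (2R,3R)-1-[4-(benzyloxy)-3-methoxyphenyl]-3-[4-(benzyloxy)-3,5-dimethoxybenzyl]-4-hydroxy-2-methylbutan-1-one | COc1cc(C(=O)[C@H](C)[C@H](CO)Cc2cc(OC)c(OCc3ccccc3)c(OC)c2)ccc1OCc1ccccc1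
F9 | step 6 | (2R,3R)-2-[4-(benzyloxy)-3,5-dimethoxybenzyl]-4-[4-(benzyloxy)-3-methoxyphenyl]-3-methyl-4-oxobutyl acetate | COc1cc(C(=O)[C@H](C)[C@H](COC(C)=O)Cc2cc(OC)c(OCc3ccccc3)c(OC)c2)ccc1OCc1ccccc1
F10 | step 4 | racemic (E)-1-[4-(benzyloxy)-3-methoxyphenyl]-4-[4-(benzyloxy)-3,5-dimethoxyphenyl]-2-methylbut-2-en-1-ol | COc1cc(C(O)/C(C)=C/Cc2cc(OC)c(OCc3ccccc3)c(OC)c2)ccc1OCc1ccccc1
F11 | step 4 | (E)-1-[4-(benzyloxy)-3-methoxyphenyl]-4-[4-(benzyloxy)-3,5-dimethoxyphenyl]-2-methylbut-2-en-1-one | COc1cc(C(=O)/C(C)=C/Cc2cc(OC)c(OCc3ccccc3)c(OC)c2)ccc1OCc1ccccc1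
F12 | step 7 | (R,Z)-2-[4-(benzyloxy)-3,5-dimethoxybenzyl]-4-[4-(benzyloxy)-3-methoxyphenyl]-3-methylbut-3-en-1-yl acetate | COc1cc(/C=C(C)\[C@H](COC(C)=O)Cc2cc(OC)c(OCc3ccccc3)c(OC)c2)ccc1OCc1ccccc1
F13 | step 2 | 2-[4-(benzyloxy)-3,5-dimethoxyphenyl]acetaldehyde | O=CCc1cc(OC)c(OCc2ccccc2)c(OC)c1
A1 | alternative 1 | (R)-4-[4-(benzyloxy)-3,5-dimethoxybenzyl]dihydrofuran-2(3H)-one | O=C1C[C@H](CO1)Cc1cc(OC)c(OCc2ccccc2)c(OC)c1
A2 | alternative 1 | (3R,4R)-4-[4-(benzyloxy)-3,5-dimethoxybenzyl]-3-methyldihydrofuran-2(3H)-one | O=C1[C@H](C)[C@H](CO1)Cc1cc(OC)c(OCc2ccccc2)c(OC)c1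
A3 | alternative 2 | (2R,3S)-2-[4-(benzyloxy)-3,5-dimethoxybenzyl]-4-[4-(benzyloxy)-3-methoxyphenyl]-3-methylbutanal | O=C[C@H](Cc1cc(OC)c(OCc2ccccc2)c(OC)c1)[C@@H](C)Cc1ccc(OCc2ccccc2)c(OC)c1
A4 | alternative 3 | (2S,3S,E)-2-[4-(benzyloxy)-3-methoxybenzyl]-3-[4-(benzyloxy)-3,5-dimethoxybenzyl]hex-4-enoic acid | COc1cc(C[C@H](C(=O)O)[C@H](/C=C/C)Cc2cc(OC)c(OCc3ccccc3)c(OC)c2)ccc1OCc1ccccc1
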